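**Plan**

- Cuts, in retrosynthetic order: (a) the allyl C–O bond to the coumarin; (b) the ring bond between the methylidene-bearing carbon and its neighbouring ring CH2; (c) the two ring C–CH3 bonds and, through a cyclopropanol, the ketone carbon with both ring CH2 groups, back to an ester and an ethyl Grignard reagent; (d) the bond from the ring CH to the later methylidene-bearing carbon, made as an alkyne addition to an alkylidene Meldrum's acid; (e) the terminal olefin of geranyl acetate.
- Enabling feature: the ring atoms C(=CH2)–CH2–CH2–C(=O) follow one another, so the CH2 bonded to the sp2 carbon is the β-carbon (homoenolate carbon) of the ketone. The ketone carbon and both CH2 groups can therefore be stored as a 1-substituted cyclopropanol, and the sp2 carbon as a 1-bromovinyl group.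
- Forward order: geranyl acetate → C1–C6 aldehyde → alkynylated Meldrum's acid → β-ethynyl ester → 1-bromovinyl ester → gem-dimethyl ester → cyclopropanol → the one carbocycle (palladium) → free allylic alcohol → coumarin ether.
- Stereochemistry: the single stereocentre (ring CH) is set in step 4 by a chiral copper catalyst and is never enolisable afterwards. Its descriptor changes from S (open-chain compounds 8–17) to R (ring compounds 18–21) only because CIP priorities change. The E-olefin of the side chain comes from geranyl acetate.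

Key step: step 10

Assumption: 4-hydroxy-5-methylcoumarin is bought, and of the two available antipodes of the P,N ligand in step 4 the one that gives the (S)-adduct 8 is used, the sense of induction being checked on the first run.

**Route**

Step 1
Reactants: 1 geranyl acetate
Product: 2 (2E)-5-(3,3-dimethyloxiran-2-yl)-3-methylpent-2-en-1-yl acetate (6,7-epoxygeranyl acetate; racemic at the oxirane CH)
Conditions: mCPBA, NaHCO3, CH2Cl2, 0 °C
Reagents that add atoms: meta-chloroperoxybenzoic acid (mCPBA), OOC(=O)c1cccc(Cl)c1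
Why: Prilezhaev epoxidation, in which the peracid reacts fastest with the electron-rich trisubstituted 6,7-olefin because the 2,3-olefin is deactivated by the allylic acetoxy group; the epoxide stereocentre (formed racemic) is erased in step 2.

Step 2
Reactants: 2 6,7-epoxygeranyl acetate
Product: 4 (2E)-3-methyl-6-oxohex-2-en-1-yl acetate, via diol 3 (not isolated)
Conditions: H5IO6, THF/H2O, 0 °C
Reagents that add atoms: none
Why: Periodic acid opens the epoxide with water at the tertiary carbon to diol 3 and cleaves it at once (Malaprade glycol cleavage), so the aldehyde keeps the former epoxide oxygen while the acetate and the 2,3-olefin are inert.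

Step 3
Reactants: 4 (2E)-3-methyl-6-oxohex-2-en-1-yl acetate; 5 Meldrum's acid
Product: 6 (2E)-6-(2,2-dimethyl-4,6-dioxo-1,3-dioxan-5-ylidene)-3-methylhex-2-en-1-yl acetate
Conditions: pyrrolidine (10 mol%), AcOH (10 mol%), 4 Å MS, CH2Cl2, 0 °C → rt
Reagents that add atoms: none
Why: Knoevenagel condensation of the highly acidic methylene of Meldrum's acid with the aldehyde under pyrrolidinium acetate catalysis; sieves, low temperature and a small excess of aldehyde are meant to hold back a second (Michael) addition of Meldrum's acid, and the alkylidene is used without storage.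

Step 4
Reactants: 6 alkylidene Meldrum's acid; 7 (trimethylsilyl)acetylene
Product: 8 (2E,6S)-6-(2,2-dimethyl-4,6-dioxo-1,3-dioxan-5-yl)-3-methyl-8-(trimethylsilyl)oct-2-en-7-yn-1-yl acetate
Conditions: Cu(OAc)2·H2O (10 mol%), sodium L-ascorbate (20 mol%), N-PINAP-type P,N ligand (10 mol%), H2O, 0 °C
Reagents that add atoms: none
Why: Copper-catalysed enantioselective conjugate alkynylation, in which ascorbate reduces Cu(OAc)2 to monovalent copper and its acetylide, bound to the atropisomeric P,N ligand, adds to one face of the doubly activated alkylidene, so that the ligand sets the only stereocentre of the synthesis (S here, the later ring CH).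

Step 5
Reactants: 8 alkynylated Meldrum's acid
Product: 11 methyl (3S,6E)-3-ethynyl-8-hydroxy-6-methyloct-6-enoate, via malonic half-ester 9 (not isolated), via acetoxy silylalkynyl ester 10 (not isolated)
Conditions: MeOH/pyridine (1:5), 100 °C (sealed); then K2CO3, MeOH, rt
Reagents that add atoms: methanol, CO
Why: Alcoholysis of the Meldrum's acid ring gives half-ester 9, which decarboxylates in hot pyridine (malonic acid decarboxylation) to methyl ester 10, and carbonate in methanol then removes the O-acetyl group (Zemplén-type transesterification) and the C-silyl group (protiodesilylation) in the same flask without touching the non-enolisable β-stereocentre.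

Step 6
Reactants: 11 methyl (3S,6E)-3-ethynyl-8-hydroxy-6-methyloct-6-enoate
Product: 12 methyl (3S,6E)-8-[(tert-butyldiphenylsilyl)oxy]-3-ethynyl-6-methyloct-6-enoate
Conditions: TBDPSCl, imidazole, CH2Cl2, rt
Reagents that add atoms: tert-butyl(chloro)diphenylsilane (TBDPSCl), CC(C)(C)[Si](Cl)(c1ccccc1)c1ccccc1
Why: Imidazole-assisted silylation of the primary allylic alcohol; the tert-butyldiphenylsilyl ether is chosen because it should tolerate the boron bromide and acetic acid of step 7, the amide base of step 8, the Grignard reagent of step 9 and carbonate at 80 °C in step 10.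

Step 7
Reactants: 12 silyl-protected alkynyl ester
Product: 14 methyl (3S,6E)-3-(1-bromoethenyl)-8-[(tert-butyldiphenylsilyl)oxy]-6-methyloct-6-enoate, via bromoalkenylborane 13 (not isolated)
Conditions: B-Br-9-BBN, CH2Cl2, 0 °C; then AcOH, 0 °C → rt
Reagents that add atoms: B-bromo-9-borabicyclo[3.3.1]nonane, BrB1C2CCCC1CCC2
Why: Hara–Suzuki bromoboration, in which B–Br adds syn across the terminal alkyne with bromine at the internal carbon to give 13 and acetic acid then cleaves the alkenyl–boron bond (protodeboronation) to leave the 2-bromo-1-alkene; the trisubstituted olefin, the ester and the silyl ether should not react with the B–Br reagent at 0 °C.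

Step 8
Reactants: 14 1-bromovinyl ester
Product: 16 methyl (3S,6E)-3-(1-bromoethenyl)-8-[(tert-butyldiphenylsilyl)oxy]-2,2,6-trimethyloct-6-enoate, via monomethyl ester 15 (not isolated)
Conditions: LiN(iPr)2, THF, −78 °C, then MeI, −78 → 0 °C; again LiN(iPr)2, THF, −78 °C, then MeI, DMPU, −78 → 0 °C
Reagents that add atoms: iodomethane, CI
Why: Two consecutive ester enolate alkylations with iodomethane build the quaternary carbon; the alkenyl bromide is inert to the amide base at −78 °C, the adjacent stereocentre carries no acidic hydrogen, and the stereocentre formed transiently in 15 vanishes with the second methylation.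

Step 9
Reactants: 16 gem-dimethyl ester
Product: 17 1-[(3S,6E)-3-(1-bromoethenyl)-8-[(tert-butyldiphenylsilyl)oxy]-2,6-dimethyloct-6-en-2-yl]cyclopropan-1-ol
Conditions: EtMgBr (3 equiv, slow addition), Ti(OiPr)4 (0.5 equiv), THF, 0 °C → rt
Reagents that add atoms: ethylmagnesium bromide, CC[Mg]Br
Why: Kulinkovich cyclopropanation, in which EtMgBr and Ti(OiPr)4 form a titanacyclopropane that acts as a 1,2-dicarbanion toward the ester carbonyl (insertion with loss of methoxide, then ring closure onto the ketone formed), α-quaternary esters being known substrates; the alkenyl bromide does not react with the Grignard reagent in the absence of a coupling catalyst.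

Step 10
Reactants: 17 cyclopropanol
Product: 18 (3R)-3-[(3E)-5-[(tert-butyldiphenylsilyl)oxy]-3-methylpent-3-en-1-yl]-2,2-dimethyl-4-methylidenecyclohexan-1-one
Conditions: Pd(OAc)2 (10 mol%), XPhos (20 mol%), Cs2CO3 (2 equiv), toluene, 80 °C
Reagents that add atoms: none
Why: Zerovalent palladium formed from Pd(OAc)2 and XPhos inserts into the alkenyl C–Br bond, carbonate deprotonates the cyclopropanol, the alkoxide binds the divalent palladium centre in a six-membered chelate, strain-driven β-carbon elimination (either CH2, they are equivalent) unmasks the ketone and places palladium on the β-methylene, and C(sp2)–C(sp3) reductive elimination forms the ring bond. The closest known reaction type is the palladium-catalysed ring-opening cross-coupling of cyclopropanols (ketone homoenolates) with aryl and alkenyl halides, run here within one molecule. The six-membered carbocycle closes by reductive elimination from a seven-membered palladacycle with the alkenyl carbon entering the ring, so its =CH2 ends up exocyclic without any later olefination. No stereocentre is created, and the existing one is not involved and bears no acidic hydrogen, so it is retained. The step needs reductive elimination to outrun β-hydride elimination of the palladium homoenolate, C–O reductive elimination and Heck insertion into the side-chain olefin; the gem-dimethyl group presses the chain toward the chelate (Thorpe–Ingold effect), the bulky electron-rich biarylphosphine speeds C–C reductive elimination, and the remote trisubstituted olefin could only be reached by a slower insertion that builds a quaternary carbon.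

Step 11
Reactants: 18 silyl-protected ring ketone
Product: 19 (3R)-3-[(3E)-5-hydroxy-3-methylpent-3-en-1-yl]-2,2-dimethyl-4-methylidenecyclohexan-1-one
Conditions: Bu4NF, THF, 0 °C → rt
Reagents that add atoms: none
Why: Fluoride-induced cleavage of the Si–O bond, driven by the strong Si–F bond; the ketone, the exocyclic methylene and the stereocentre should be inert to Bu4NF at these temperatures.

Step 12
Reactants: 19 allylic alcohol; 20 4-hydroxy-5-methylcoumarin
Product: 21 4-{[(2E)-5-[(1R)-2,2-dimethyl-6-methylidene-3-oxocyclohexyl]-3-methylpent-2-en-1-yl]oxy}-5-methyl-2H-chromen-2-one (target)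
Conditions: PPh3, DIAD, THF, 0 °C → rt
Reagents that add atoms: none
Why: Mitsunobu etherification, in which the acidic 4-hydroxycoumarin (a vinylogous carboxylic acid) protonates the betaine and its oxygen displaces the alkoxyphosphonium of the primary allylic alcohol by SN2, which favours the 4-O-allyl ether over C-3 alkylation and leaves the E-olefin and the stereocentre untouched.

**Compound list**

1 | geranyl acetate, (2E)-3,7-dimethylocta-2,6-dien-1-yl acetate | CC(C)=CCC/C(C)=C/COC(C)=O | starting material
2 | (2E)-5-(3,3-dimethyloxiran-2-yl)-3-methylpent-2-en-1-yl acetate (racemic epoxide) | CC1(C)OC1CC/C(C)=C/COC(C)=O | intermediate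
3 | (2E)-6,7-dihydroxy-3,7-dimethyloct-2-en-1-yl acetate | CC(C)(O)C(O)CC/C(C)=C/COC(C)=O | intermediate (not isolated)
4 | (2E)-3-methyl-6-oxohex-2-en-1-yl acetate | O=CCC/C(C)=C/COC(C)=O | intermediate
5 | Meldrum's acid, 2,2-dimethyl-1,3-dioxane-4,6-dione | CC1(C)OC(=O)CC(=O)O1 | starting material
6 | (2E)-6-(2,2-dimethyl-4,6-dioxo-1,3-dioxan-5-ylidene)-3-methylhex-2-en-1-yl acetate | CC1(C)OC(=O)C(=CCC/C(C)=C/COC(C)=O)C(=O)O1 | intermediate
7 | (trimethylsilyl)acetylene | C#C[Si](C)(C)C | starting material
8 | (2E,6S)-6-(2,2-dimethyl-4,6-dioxo-1,3-dioxan-5-yl)-3-methyl-8-(trimethylsilyl)oct-2-en-7-yn-1-yl acetate | CC1(C)OC(=O)C(C(=O)O1)[C@H](CC/C(C)=C/COC(C)=O)C#C[Si](C)(C)C | intermediate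
9 | 2-[(3S,6E)-8-acetoxy-6-methyl-1-(trimethylsilyl)oct-6-en-1-yn-3-yl]-3-methoxy-3-oxopropanoic acid (epimers at the malonate carbon) | COC(=O)C(C(O)=O)[C@H](CC/C(C)=C/COC(C)=O)C#C[Si](C)(C)C | intermediate (not isolated)
10 | methyl (3S,6E)-8-acetoxy-6-methyl-3-[(trimethylsilyl)ethynyl]oct-6-enoate | COC(=O)C[C@H](CC/C(C)=C/COC(C)=O)C#C[Si](C)(C)C | intermediate (not isolated)
11 | methyl (3S,6E)-3-ethynyl-8-hydroxy-6-methyloct-6-enoate | COC(=O)C[C@H](CC/C(C)=C/CO)C#C | intermediate
12 | methyl (3S,6E)-8-[(tert-butyldiphenylsilyl)oxy]-3-ethynyl-6-methyloct-6-enoate | COC(=O)C[C@H](CC/C(C)=C/CO[Si](c1ccccc1)(c1ccccc1)C(C)(C)C)C#C | intermediate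
13 | methyl (3S,6E)-3-[(Z)-2-(9-borabicyclo[3.3.1]nonan-9-yl)-1-bromoethenyl]-8-[(tert-butyldiphenylsilyl)oxy]-6-methyloct-6-enoate | COC(=O)C[C@H](CC/C(C)=C/CO[Si](c1ccccc1)(c1ccccc1)C(C)(C)C)/C(Br)=C/B1C2CCCC1CCC2 | intermediate (not isolated)
14 | methyl (3S,6E)-3-(1-bromoethenyl)-8-[(tert-butyldiphenylsilyl)oxy]-6-methyloct-6-enoate | COC(=O)C[C@H](CC/C(C)=C/CO[Si](c1ccccc1)(c1ccccc1)C(C)(C)C)C(Br)=C | intermediate
15 | methyl (3S,6E)-3-(1-bromoethenyl)-8-[(tert-butyldiphenylsilyl)oxy]-2,6-dimethyloct-6-enoate (C2 epimers) | COC(=O)C(C)[C@H](CC/C(C)=C/CO[Si](c1ccccc1)(c1ccccc1)C(C)(C)C)C(Br)=C | intermediate (not isolated)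
16 | methyl (3S,6E)-3-(1-bromoethenyl)-8-[(tert-butyldiphenylsilyl)oxy]-2,2,6-trimethyloct-6-enoate | COC(=O)C(C)(C)[C@H](CC/C(C)=C/CO[Si](c1ccccc1)(c1ccccc1)C(C)(C)C)C(Br)=C | intermediate
17 | 1-[(3S,6E)-3-(1-bromoethenyl)-8-[(tert-butyldiphenylsilyl)oxy]-2,6-dimethyloct-6-en-2-yl]cyclopropan-1-ol | OC1(CC1)C(C)(C)[C@H](CC/C(C)=C/CO[Si](c1ccccc1)(c1ccccc1)C(C)(C)C)C(Br)=C | intermediate (precursor of the key step)
18 | (3R)-3-[(3E)-5-[(tert-butyldiphenylsilyl)oxy]-3-methylpent-3-en-1-yl]-2,2-dimethyl-4-methylidenecyclohexan-1-one | C=C1CCC(=O)C(C)(C)[C@@H]1CC/C(C)=C/CO[Si](c1ccccc1)(c1ccccc1)C(C)(C)C | intermediate (product of the key step)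
19 | (3R)-3-[(3E)-5-hydroxy-3-methylpent-3-en-1-yl]-2,2-dimethyl-4-methylidenecyclohexan-1-one | C=C1CCC(=O)C(C)(C)[C@@H]1CC/C(C)=C/CO | intermediate
20 | 4-hydroxy-5-methylcoumarin, 4-hydroxy-5-methyl-2H-chromen-2-one | Cc1cccc2oc(=O)cc(O)c12 | starting material
21 | 4-{[(2E)-5-[(1R)-2,2-dimethyl-6-methylidene-3-oxocyclohexyl]-3-methylpent-2-en-1-yl]oxy}-5-methyl-2H-chromen-2-one | C=C1CCC(=O)C(C)(C)[C@@H]1CC/C(C)=C/COc1cc(=O)oc2cccc(C)c12 | target

**Step count**

Total: 12 steps. Longest linear sequence: 12 steps (1 → 21); compounds 5, 7 and 20 enter as purchased materials.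

**Steps most likely to fail**

1. Step 10 (ring closure). β-Hydride elimination from the palladium homoenolate (giving a vinyl ketone and a reduced alkene), C–O reductive elimination from the chelated alkoxide, or Heck insertion into the side-chain olefin may outpace the C–C reductive elimination. Fallback, from 16 and back at 18: the same ring bond is made by an intramolecular B-alkyl Suzuki–Miyaura coupling with the ketone carbon held at the carbinol level. Ester 16 is reduced with iBu2AlH (CH2Cl2, −78 → 0 °C) to the neopentyl alcohol F1 and oxidised with Dess–Martin periodinane to aldehyde F2. CH2=CHMgBr gives the allylic alcohol F3 (epimers, of no consequence), which is silylated (Et3SiCl, imidazole) to the triethylsilyl ether F4. 9-BBN hydroborates only the monosubstituted vinyl group to the alkylborane F5, which is not isolated; PdCl2(dppf) and aqueous K3PO4 in THF/DMF at 60 °C then close the ring to the silyl-protected methylidenecyclohexanol F6. PPTS in MeOH removes the triethylsilyl group to give the ring alcohol F7, and Dess–Martin oxidation returns to 18.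

2. Step 9 (cyclopropanol formation). Reaction of the titanacyclopropane with the neopentyl-type ester carbonyl may be too slow, so that plain Grignard addition or reduction of the ester, or reduction of the C–Br bond by low-valent titanium, takes over. Fallback, from 16 and back at 17: the cyclopropanol is built by cyclopropanation of a silyl enol ether. Ester 16 is taken through alcohol F1 to aldehyde F2 as described above. MeMgBr gives the secondary alcohol F8 and Dess–Martin oxidation the methyl ketone F9, which can enolise only toward its methyl group, so Me3SiOTf/Et3N gives the single silyl enol ether F10. Simmons–Smith cyclopropanation in the Furukawa manner (Et2Zn, CH2I2, 1.1 equiv, CH2Cl2, 0 °C) of this most electron-rich olefin gives the siloxycyclopropane F11, and catalytic K2CO3 in MeOH at 0 °C releases 17.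

3. Step 4 (asymmetric alkynylation, together with the alkylidene from step 3). Addition of the silylacetylide to an unbranched alkylidene Meldrum's acid may be slow, facial selectivity may erode, and already in step 3 a second Michael addition of Meldrum's acid may consume the alkylidene. Fallback, from 4 and back at 11: the stereocentre is set on an enal by rhodium catalysis. Aldehyde 4 is homologated with Ph3P=CHCHO (toluene, 80 °C) to the (2E)-enal F12. Conjugate alkynylation with (triisopropylsilyl)acetylene ([Rh(OAc)(C2H4)2]2, DTBM-segphos antipode giving the S product, MeOH, 40 °C) gives the β-alkynyl aldehyde F13. Pinnick oxidation (NaClO2, NaH2PO4, 2-methyl-2-butene, t-BuOH/H2O) gives acid F14, and Me3SiCHN2 in MeOH/toluene gives methyl ester F15. K2CO3 in MeOH removes the acetate to give hydroxy ester F16, and Bu4NF (THF, 0 °C) removes the C-silyl group to rejoin the route at 11.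

**Further compounds**

F1 | step 10 | (3S,6E)-3-(1-bromoethenyl)-8-[(tert-butyldiphenylsilyl)oxy]-2,2,6-trimethyloct-6-en-1-ol | OCC(C)(C)[C@H](CC/C(C)=C/CO[Si](c1ccccc1)(c1ccccc1)C(C)(C)C)C(Br)=C
F2 | step 10 | (3S,6E)-3-(1-bromoethenyl)-8-[(tert-butyldiphenylsilyl)oxy]-2,2,6-trimethyloct-6-enal | O=CC(C)(C)[C@H](CC/C(C)=C/CO[Si](c1ccccc1)(c1ccccc1)C(C)(C)C)C(Br)=C
F3 | step 10 | (5S,8E)-5-(1-bromoethenyl)-10-[(tert-butyldiphenylsilyl)oxy]-4,4,8-trimethyldeca-1,8-dien-3-ol (C3 epimers) | C=CC(O)C(C)(C)[C@H](CC/C(C)=C/CO[Si](c1ccccc1)(c1ccccc1)C(C)(C)C)C(Br)=C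
F4 | step 10 | triethylsilyl ether of F3, (5S,8E)-5-(1-bromoethenyl)-10-[(tert-butyldiphenylsilyl)oxy]-4,4,8-trimethyl-3-[(triethylsilyl)oxy]deca-1,8-diene | C=CC(O[Si](CC)(CC)CC)C(C)(C)[C@H](CC/C(C)=C/CO[Si](c1ccccc1)(c1ccccc1)C(C)(C)C)C(Br)=C
F5 | step 10 | 9-[(5S,8E)-5-(1-bromoethenyl)-10-[(tert-butyldiphenylsilyl)oxy]-4,4,8-trimethyl-3-[(triethylsilyl)oxy]dec-8-en-1-yl]-9-borabicyclo[3.3.1]nonane | CC[Si](CC)(CC)OC(CCB1C2CCCC1CCC2)C(C)(C)[C@H](CC/C(C)=C/CO[Si](c1ccccc1)(c1ccccc1)C(C)(C)C)C(Br)=C
F6 | step 10 | triethylsilyl ether of (3R)-3-[(3E)-5-[(tert-butyldiphenylsilyl)oxy]-3-methylpent-3-en-1-yl]-2,2-dimethyl-4-methylidenecyclohexan-1-ol (C1 epimers) | C=C1CCC(O[Si](CC)(CC)CC)C(C)(C)[C@@H]1CC/C(C)=C/CO[Si](c1ccccc1)(c1ccccc1)C(C)(C)C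
F7 | step 10 | (3R)-3-[(3E)-5-[(tert-butyldiphenylsilyl)oxy]-3-methylpent-3-en-1-yl]-2,2-dimethyl-4-methylidenecyclohexan-1-ol (C1 epimers) | C=C1CCC(O)C(C)(C)[C@@H]1CC/C(C)=C/CO[Si](c1ccccc1)(c1ccccc1)C(C)(C)C
F8 | step 9 | (4S,7E)-4-(1-bromoethenyl)-9-[(tert-butyldiphenylsilyl)oxy]-3,3,7-trimethylnon-7-en-2-ol (C2 epimers) | CC(O)C(C)(C)[C@H](CC/C(C)=C/CO[Si](c1ccccc1)(c1ccccc1)C(C)(C)C)C(Br)=C
F9 | step 9 | (4S,7E)-4-(1-bromoethenyl)-9-[(tert-butyldiphenylsilyl)oxy]-3,3,7-trimethylnon-7-en-2-one | CC(=O)C(C)(C)[C@H](CC/C(C)=C/CO[Si](c1ccccc1)(c1ccccc1)C(C)(C)C)C(Br)=C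
F10 | step 9 | {[(4S,7E)-4-(1-bromoethenyl)-9-[(tert-butyldiphenylsilyl)oxy]-3,3,7-trimethylnona-1,7-dien-2-yl]oxy}trimethylsilane | C=C(O[Si](C)(C)C)C(C)(C)[C@H](CC/C(C)=C/CO[Si](c1ccccc1)(c1ccccc1)C(C)(C)C)C(Br)=C
F11 | step 9 | {1-[(3S,6E)-3-(1-bromoethenyl)-8-[(tert-butyldiphenylsilyl)oxy]-2,6-dimethyloct-6-en-2-yl]cyclopropoxy}trimethylsilane | C[Si](C)(C)OC1(CC1)C(C)(C)[C@H](CC/C(C)=C/CO[Si](c1ccccc1)(c1ccccc1)C(C)(C)C)C(Br)=C
F12 | step 4 | (2E,6E)-3-methyl-8-oxoocta-2,6-dien-1-yl acetate | O=C/C=C/CC/C(C)=C/COC(C)=O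
F13 | step 4 | (2E,6S)-3-methyl-8-oxo-6-{[tri(propan-2-yl)silyl]ethynyl}oct-2-en-1-yl acetate | O=CC[C@H](CC/C(C)=C/COC(C)=O)C#C[Si](C(C)C)(C(C)C)C(C)C
F14 | step 4 | (3S,6E)-8-acetoxy-6-methyl-3-{[tri(propan-2-yl)silyl]ethynyl}oct-6-enoic acid | OC(=O)C[C@H](CC/C(C)=C/COC(C)=O)C#C[Si](C(C)C)(C(C)C)C(C)C
F15 | step 4 | methyl (3S,6E)-8-acetoxy-6-methyl-3-{[tri(propan-2-yl)silyl]ethynyl}oct-6-enoate | COC(=O)C[C@H](CC/C(C)=C/COC(C)=O)C#C[Si](C(C)C)(C(C)C)C(C)C
F16 | step 4 | methyl (3S,6E)-8-hydroxy-6-methyl-3-{[tri(propan-2-yl)silyl]ethynyl}oct-6-enoate | COC(=O)C[C@H](CC/C(C)=C/CO)C#C[Si](C(C)C)(C(C)C)C(C)C
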